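**Plan**

- Target 18 is a flavanone with a single stereocentre (C2). Ring A carries 5,7-dihydroxy and 6-prenyl groups; ring B is a 4-hydroxy-3,5-diprenylphenyl group.
- Retrosynthesis: (a) remove three MOM ethers; (b) cut ring C at C2–C3 and C4–C4a in one stroke, which gives an O-aryl oxocarbenium ion (O1=C2) and a silylated ynol ether as the C3–C4 unit at the ketene oxidation level; (c) cut O1–C2 of the mixed acetal 13 to ring A phenol 6 and ring B acetal 10; (d) trace the prenyl groups to a directed lithiation (ring A) and a Stille coupling (ring B).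
- Enabling feature: C2 is a benzylic carbon that bears O1 and the 4-oxygenated ring B, so it ionises easily to an aryl oxocarbenium ion. C4a lies ortho to O1, next to O5 and para to O7 of the phloroglucinol ring A, so it is a strong carbon nucleophile. Ring A has its prenyl group para to O1, so the two carbons ortho to O1 are equivalent and closure can give only the 6-prenyl pattern.
- Forward order: phenol 6 (steps 1–3) and acetal 10 (steps 4–6) are joined through O1–C2 (step 7), ring C is closed (step 8), and the phenols are unmasked (step 9).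
- Stereochemistry: C2 is set in step 8 by a chiral squaramide-bound triflate counter-anion. The acetal centre of 13 is racemic and is erased on ionisation. No later step is basic.

Key step: step 8

Remark: the target as drawn has the 2R configuration (O1 > C1' > C3 > H), and the route is written for this enantiomer.
Remark: SQ is the chiral squaramide 3-{[3,5-bis(trifluoromethyl)phenyl]amino}-4-{[3,3-dimethyl-1-oxo-1-[2-(phenanthren-9-yl)pyrrolidin-1-yl]butan-2-yl]amino}cyclobut-3-ene-1,2-dione (one enantiomer of the unlike diastereomer); the sense of induction of a new reaction cannot be assigned in advance, so the antipode that gives 2R is to be fixed in a pilot run.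
Remark: (ethoxyethynyl)trimethylsilane 14 is assumed to be purchasable; if not, it is one step from ethoxyacetylene (n-BuLi, Me3SiCl).

**Route**

Step 1
Reactants: 1 resorcinol (benzene-1,3-diol)
Product: 2 1,3-bis(methoxymethoxy)benzene
Conditions: MOMCl (2.4 equiv), i-Pr2NEt (3 equiv), CH2Cl2, 0 °C to rt
Reagents that add atoms: chloromethyl methyl ether (MOMCl), COCCl
Why: Double Williamson-type O-alkylation of the two phenols by the reactive α-chloro ether gives the bis-MOM ether, whose two acetal oxygens are needed to direct the lithiation of step 2.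

Step 2
Reactants: 2 1,3-bis(methoxymethoxy)benzene
Product: 4 1,3-bis(methoxymethoxy)-2-(3-methylbut-2-en-1-yl)benzene, via aryllithium 3 (not isolated)
Conditions: n-BuLi (1.1 equiv), THF, 0 °C; then prenyl bromide (1.2 equiv), –78 °C to rt
Reagents that add atoms: 1-bromo-3-methylbut-2-ene (prenyl bromide), CC(C)=CCBr
Why: Directed ortho-metalation: the two MOM ethers jointly direct n-BuLi to the carbon between them and the aryllithium 3 displaces bromide from the primary carbon of prenyl bromide (SN2), which installs the linear prenyl group of ring A.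

Step 3
Reactants: 4 1,3-bis(methoxymethoxy)-2-(3-methylbut-2-en-1-yl)benzene
Product: 6 3,5-bis(methoxymethoxy)-4-(3-methylbut-2-en-1-yl)phenol, via aryl pinacol boronate 5 (not isolated)
Conditions: [Ir(OMe)(cod)]2 (1.5 mol%), 4,4'-di-tert-butyl-2,2'-bipyridine (3 mol%), B2pin2 (1.0 equiv), THF, 60 °C; then aq. NaOH, 30% H2O2, 0 °C to rt
Reagents that add atoms: hydrogen peroxide, OO
Why: Sterically controlled iridium-catalysed aromatic C–H borylation should take the only ring C–H without an ortho substituent (para to the prenyl group), the hindered trisubstituted alkene being a poor substrate for the iridium boryl species, and alkaline peroxide then replaces boron by oxygen at the same carbon without epoxidising the alkene.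

Step 4
Reactants: 7 3,5-dibromo-4-hydroxybenzaldehyde
Product: 8 3,5-dibromo-4-(methoxymethoxy)benzaldehyde
Conditions: MOMCl (1.3 equiv), i-Pr2NEt (1.5 equiv), CH2Cl2, 0 °C to rt
Reagents that add atoms: chloromethyl methyl ether (MOMCl), COCCl
Why: O-alkylation of the acidic 2,6-dibromophenol masks the phenol for the organometallic and acetal chemistry that follows.

Step 5
Reactants: 8 3,5-dibromo-4-(methoxymethoxy)benzaldehyde
Product: 9 4-(methoxymethoxy)-3,5-bis(3-methylbut-2-en-1-yl)benzaldehyde
Conditions: tributyl(3-methylbut-2-en-1-yl)stannane (2.5 equiv), Pd(PPh3)4 (5 mol%), DMF, 95 °C; aq. KF work-up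
Reagents that add atoms: tributyl(3-methylbut-2-en-1-yl)stannane, CCCC[Sn](CCCC)(CCCC)CC=C(C)C
Why: Double Stille coupling: oxidative addition into the C–Br bonds activated by the para-formyl group and transfer of the prenyl group from tin with C–C bond formation at its CH2 terminus, as is usual for prenylstannanes, gives the 3,5-diprenyl pattern of ring B while the aldehyde and the MOM ether are inert under these neutral conditions.

Step 6
Reactants: 9 4-(methoxymethoxy)-3,5-bis(3-methylbut-2-en-1-yl)benzaldehyde
Product: 10 5-(dimethoxymethyl)-2-(methoxymethoxy)-1,3-bis(3-methylbut-2-en-1-yl)benzene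
Conditions: HC(OMe)3 (3 equiv), MeOH, pyridinium p-toluenesulfonate (5 mol%), rt; then Et3N
Reagents that add atoms: trimethyl orthoformate, COC(OC)OC
Why: Acid-catalysed acetalisation driven by the orthoformate, with the weak acid PPTS chosen so that the aryl MOM ether and the alkenes are not attacked.

Step 7
Reactants: 10 5-(dimethoxymethyl)-2-(methoxymethoxy)-1,3-bis(3-methylbut-2-en-1-yl)benzene; 6 3,5-bis(methoxymethoxy)-4-(3-methylbut-2-en-1-yl)phenol
Product: 13 5-{[3,5-bis(methoxymethoxy)-4-(3-methylbut-2-en-1-yl)phenoxy](methoxy)methyl}-2-(methoxymethoxy)-1,3-bis(3-methylbut-2-en-1-yl)benzene, via α-chloro ether 11 (not isolated), via sodium phenoxide 12 (not isolated)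
Conditions: 10, AcCl (1.05 equiv), CH2Cl2, 0 °C to rt, then evaporation; separately 6, NaH (1.1 equiv), THF/DMF, 0 °C; combined at –40 °C, then 0 °C; chromatography on Et3N-deactivated silica
Reagents that add atoms: none
Why: Acetyl chloride converts the benzaldehyde-type dimethyl acetal into the α-chloro ether 11 (this acetal ionises far more readily than the formaldehyde-type MOM acetal), and the sodium phenoxide 12 is O-alkylated by 11 in an SN1-like Williamson reaction as in a MOM protection; the new acetal carbon is racemic, which is of no consequence because it becomes planar in step 8.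

Step 8
Reactants: 13 mixed O-aryl O-methyl acetal; 14 (ethoxyethynyl)trimethylsilane
Product: 17 (2R)-5,7-bis(methoxymethoxy)-2-[4-(methoxymethoxy)-3,5-bis(3-methylbut-2-en-1-yl)phenyl]-6-(3-methylbut-2-en-1-yl)-2,3-dihydro-4H-chromen-4-one, via C3-silylated 4-ethoxy-2H-chromene 15 (not isolated), via 4-ethoxy-2H-chromene 16 (not isolated)
Conditions: 14 (2.5 equiv), squaramide SQ (10 mol%), Me3SiOTf (15 mol%), t-BuOMe, –78 °C; then Et3N; then THF, 1 M aq. HCl, 0 °C
Reagents that add atoms: water, O
Why: Proposed new method: the squaramide-bound Me3SiOTf should silylate the more basic methoxy oxygen of 13 and expel Me3SiOMe, leaving the O-aryl oxocarbenium ion (O1=C2) paired with the chiral squaramide–triflate anion; the silicon-bearing carbon of 14 then attacks C2 (bond C2–C3) to give a β-silyl-stabilised ketene oxonium ion whose sp carbon C4 is captured by C4a of ring A (bond C4–C4a), and the proton lost on rearomatisation removes the C3 silyl group of 15 by ipso-protonation, which returns Me3SiOTf and closes the catalytic cycle at 16. The closest known reaction types are the Lewis acid-promoted oxa-Povarov (4+2) annulation of aryl oxocarbenium ions with alkenes, the enantioselective addition of silyl nucleophiles to acetal-derived aryl oxocarbenium ions under hydrogen-bond-donor/silyl triflate ion-pair catalysis, and the Povarov reaction of N-aryl iminium ions under chiral anion-binding catalysis; an enantioselective version with an O-aryl oxocarbenium ion and an alkynyl ether is new. Ring C closes in the second event by a 6-exo-dig Friedel–Crafts attack of C4a on the cumulated carbon C4, so that the whole process is a stepwise cationic hetero-(4+2) annulation of the 2-oxadiene O1=C2/C8a=C4a with the alkyne. The only new stereocentre, C2, is fixed in the first C–C bond formation, where the chiral anion complex shields one face of the planar oxocarbenium ion, and the catalyst antipode is chosen so that the 2R product forms. The step needs (a) loss of methoxide and not of aryloxide, secured by the oxophilic silyl Lewis acid, (b) attack by 14 and not by the three prenyl alkenes, secured by the much higher nucleophilicity of the ynol ether, (c) closure on C4a and not on O1, secured by the three oxygen substituents ortho and para to C4a, and (d) no regiochemical choice, because ring A with its prenyl group para to O1 offers two equivalent ortho carbons. Cold aqueous acid then hydrolyses the enol ether 16 (and any remaining 15) to the ketone 17 without touching the MOM ethers or C2.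

Step 9
Reactants: 17 (2R)-5,7-bis(methoxymethoxy)-2-[4-(methoxymethoxy)-3,5-bis(3-methylbut-2-en-1-yl)phenyl]-6-(3-methylbut-2-en-1-yl)-2,3-dihydro-4H-chromen-4-one
Product: 18 (2R)-5,7-dihydroxy-2-[4-hydroxy-3,5-bis(3-methylbut-2-en-1-yl)phenyl]-6-(3-methylbut-2-en-1-yl)-2,3-dihydro-4H-chromen-4-one
Conditions: 3 M aq. HCl/MeOH (1:4), 40 °C
Reagents that add atoms: none
Why: Acid-catalysed transacetalisation of the three MOM ethers to dimethoxymethane is the standard unmasking of prenylated flavanones; in the absence of base C2 cannot epimerise by retro-oxa-Michael ring opening, and the moderate temperature should keep the prenyl groups from cyclising onto the neighbouring phenols.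

**Compound list**

1 | resorcinol (benzene-1,3-diol) | Oc1cccc(O)c1 | starting material
2 | 1,3-bis(methoxymethoxy)benzene | COCOc1cccc(OCOC)c1 | intermediate
3 | [2,6-bis(methoxymethoxy)phenyl]lithium | [Li]c1c(OCOC)cccc1OCOC | intermediate (not isolated)
4 | 1,3-bis(methoxymethoxy)-2-(3-methylbut-2-en-1-yl)benzene | CC(C)=CCc1c(OCOC)cccc1OCOC | intermediate
5 | 2-[3,5-bis(methoxymethoxy)-4-(3-methylbut-2-en-1-yl)phenyl]-4,4,5,5-tetramethyl-1,3,2-dioxaborolane | CC(C)=CCc1c(OCOC)cc(cc1OCOC)B1OC(C)(C)C(C)(C)O1 | intermediate (not isolated)
6 | 3,5-bis(methoxymethoxy)-4-(3-methylbut-2-en-1-yl)phenol | CC(C)=CCc1c(OCOC)cc(O)cc1OCOC | intermediate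
7 | 3,5-dibromo-4-hydroxybenzaldehyde | O=Cc1cc(Br)c(O)c(Br)c1 | starting material
8 | 3,5-dibromo-4-(methoxymethoxy)benzaldehyde | COCOc1c(Br)cc(C=O)cc1Br | intermediate
9 | 4-(methoxymethoxy)-3,5-bis(3-methylbut-2-en-1-yl)benzaldehyde | CC(C)=CCc1cc(C=O)cc(CC=C(C)C)c1OCOC | intermediate
10 | 5-(dimethoxymethyl)-2-(methoxymethoxy)-1,3-bis(3-methylbut-2-en-1-yl)benzene | CC(C)=CCc1cc(C(OC)OC)cc(CC=C(C)C)c1OCOC | intermediate
11 | 5-[chloro(methoxy)methyl]-2-(methoxymethoxy)-1,3-bis(3-methylbut-2-en-1-yl)benzene, racemic | CC(C)=CCc1cc(C(Cl)OC)cc(CC=C(C)C)c1OCOC | intermediate (not isolated)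
12 | sodium 3,5-bis(methoxymethoxy)-4-(3-methylbut-2-en-1-yl)phenoxide | CC(C)=CCc1c(OCOC)cc([O-])cc1OCOC.[Na+] | intermediate (not isolated)
13 | 5-{[3,5-bis(methoxymethoxy)-4-(3-methylbut-2-en-1-yl)phenoxy](methoxy)methyl}-2-(methoxymethoxy)-1,3-bis(3-methylbut-2-en-1-yl)benzene, racemic mixed O-aryl O-methyl acetal | CC(C)=CCc1cc(C(OC)Oc2cc(OCOC)c(CC=C(C)C)c(OCOC)c2)cc(CC=C(C)C)c1OCOC | intermediate
14 | (ethoxyethynyl)trimethylsilane | CCOC#C[Si](C)(C)C | starting material
15 | [(2S)-4-ethoxy-5,7-bis(methoxymethoxy)-2-[4-(methoxymethoxy)-3,5-bis(3-methylbut-2-en-1-yl)phenyl]-6-(3-methylbut-2-en-1-yl)-2H-chromen-3-yl]trimethylsilane; same spatial arrangement at C2 as in 18, the descriptor is S only because silicon raises the rank of C3 | CC(C)=CCc1cc([C@H]2C([Si](C)(C)C)=C(OCC)c3c(cc(OCOC)c(CC=C(C)C)c3OCOC)O2)cc(CC=C(C)C)c1OCOC | intermediate (not isolated)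
16 | (2R)-4-ethoxy-5,7-bis(methoxymethoxy)-2-[4-(methoxymethoxy)-3,5-bis(3-methylbut-2-en-1-yl)phenyl]-6-(3-methylbut-2-en-1-yl)-2H-chromene | CC(C)=CCc1cc([C@H]2C=C(OCC)c3c(cc(OCOC)c(CC=C(C)C)c3OCOC)O2)cc(CC=C(C)C)c1OCOC | intermediate (not isolated)
17 | (2R)-5,7-bis(methoxymethoxy)-2-[4-(methoxymethoxy)-3,5-bis(3-methylbut-2-en-1-yl)phenyl]-6-(3-methylbut-2-en-1-yl)-2,3-dihydro-4H-chromen-4-one | CC(C)=CCc1cc([C@H]2CC(=O)c3c(cc(OCOC)c(CC=C(C)C)c3OCOC)O2)cc(CC=C(C)C)c1OCOC | intermediate
18 | (2R)-5,7-dihydroxy-2-[4-hydroxy-3,5-bis(3-methylbut-2-en-1-yl)phenyl]-6-(3-methylbut-2-en-1-yl)-2,3-dihydro-4H-chromen-4-one | CC(C)=CCc1cc([C@H]2CC(=O)c3c(cc(O)c(CC=C(C)C)c3O)O2)cc(CC=C(C)C)c1O | target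

**Step count and risks**

Total: 9 steps. Longest linear sequence: 6 steps (steps 1–3 or 4–6, then 7–9).

The three steps most likely to fail are step 8, step 3 and step 7, in that order.

Step 8 (proposed new method). The facial selectivity of the addition to the oxocarbenium ion may be poor. Adventitious protons may ionise 13 with loss of the aryloxy group instead of the methoxy group. The ketene oxonium ion may close on O1 (alkyne–carbonyl metathesis pathway) instead of on C4a. The vinylogous acetal of 15 and 16 may open before hydrolysis and erode the configuration at C2.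

The fallback makes the two bonds in separate, known operations and sets out from 13. A Mukaiyama-type addition of 1-(tert-butyldimethylsilyloxy)-1-methoxyethene to 13 under the same SQ/Me3SiOTf pair (SQ used as whichever enantiomer delivers 3R) in t-BuOMe at –78 °C (the addition of silyl ketene acetals to acetal-derived aryl oxocarbenium ions is the established use of this ion-pair system) should give methyl (3R)-3-[3,5-bis(methoxymethoxy)-4-(3-methylbut-2-en-1-yl)phenoxy]-3-[4-(methoxymethoxy)-3,5-bis(3-methylbut-2-en-1-yl)phenyl]propanoate F1. The ester is cleaved without base by Me3SnOH in 1,2-dichloroethane at 70 °C, so that no retro-oxa-Michael elimination is invited, to give (3R)-3-[3,5-bis(methoxymethoxy)-4-(3-methylbut-2-en-1-yl)phenoxy]-3-[4-(methoxymethoxy)-3,5-bis(3-methylbut-2-en-1-yl)phenyl]propanoic acid F2. Activation with (CF3CO)2O in CH2Cl2 at 0 °C should bring about the intramolecular Friedel–Crafts acylation at the carbon ortho to O1, which comes back to the route at 17. If the enantiomeric purity needs upgrading, 17 is passed over a chiral stationary phase.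

Step 3. The iridium boryl and hydride species may hydroborate, isomerise or borylate the prenyl alkene, and the electron-rich ring may be borylated slowly.

The fallback changes the order so that no alkene is present during the borylation, and sets out from 2. Borylation of 2 with the same catalyst at the carbon meta to both MOM ethers should give 2-[3,5-bis(methoxymethoxy)phenyl]-4,4,5,5-tetramethyl-1,3,2-dioxaborolane F3, and NaOH/H2O2 then gives 3,5-bis(methoxymethoxy)phenol F4. Silylation (i-Pr3SiCl, imidazole, DMF) gives [3,5-bis(methoxymethoxy)phenoxy]tri(propan-2-yl)silane F5. n-BuLi in THF at 0 °C lithiates between the two MOM ethers, away from the bulky silyl ether, to give [2,6-bis(methoxymethoxy)-4-{[tri(propan-2-yl)silyl]oxy}phenyl]lithium F6. Prenyl bromide gives [3,5-bis(methoxymethoxy)-4-(3-methylbut-2-en-1-yl)phenoxy]tri(propan-2-yl)silane F7, and Bu4NF in THF releases the phenol, which comes back to the route at 6.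

Step 7. The aryl MOM ether may be lost, or HCl may add to a prenyl group, while the chloro ether is made. The phenoxide may be alkylated at carbon instead of oxygen. The labile mixed acetal may hydrolyse on isolation.

The fallback avoids the chloro ether and the strong base and sets out from 10 and 6. A direct transacetalisation (pyridinium p-toluenesulfonate (5 mol%), toluene, 5 Å molecular sieves, 40 °C under slightly reduced pressure to remove methanol) exchanges one methoxy group of 10 for the phenol oxygen of 6 and comes back to the route at 13, used crude after filtration through basic alumina. This fallback makes no new compound (F0).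

**Further compounds**

F1 | step 8 | methyl (3R)-3-[3,5-bis(methoxymethoxy)-4-(3-methylbut-2-en-1-yl)phenoxy]-3-[4-(methoxymethoxy)-3,5-bis(3-methylbut-2-en-1-yl)phenyl]propanoate | CC(C)=CCc1cc([C@@H](CC(=O)OC)Oc2cc(OCOC)c(CC=C(C)C)c(OCOC)c2)cc(CC=C(C)C)c1OCOC
F2 | step 8 | (3R)-3-[3,5-bis(methoxymethoxy)-4-(3-methylbut-2-en-1-yl)phenoxy]-3-[4-(methoxymethoxy)-3,5-bis(3-methylbut-2-en-1-yl)phenyl]propanoic acid | CC(C)=CCc1cc([C@@H](CC(=O)O)Oc2cc(OCOC)c(CC=C(C)C)c(OCOC)c2)cc(CC=C(C)C)c1OCOC
F3 | step 3 | 2-[3,5-bis(methoxymethoxy)phenyl]-4,4,5,5-tetramethyl-1,3,2-dioxaborolane | COCOc1cc(OCOC)cc(c1)B1OC(C)(C)C(C)(C)O1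
F4 | step 3 | 3,5-bis(methoxymethoxy)phenol | COCOc1cc(O)cc(OCOC)c1
F5 | step 3 | [3,5-bis(methoxymethoxy)phenoxy]tri(propan-2-yl)silane | COCOc1cc(OCOC)cc(O[Si](C(C)C)(C(C)C)C(C)C)c1
F6 | step 3 | [2,6-bis(methoxymethoxy)-4-{[tri(propan-2-yl)silyl]oxy}phenyl]lithium | [Li]c1c(OCOC)cc(O[Si](C(C)C)(C(C)C)C(C)C)cc1OCOC
F7 | step 3 | [3,5-bis(methoxymethoxy)-4-(3-methylbut-2-en-1-yl)phenoxy]tri(propan-2-yl)silane | CC(C)=CCc1c(OCOC)cc(O[Si](C(C)C)(C(C)C)C(C)C)cc1OCOC
F0 | step 7 | none | none
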